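**Numbering used throughout:** 1 2,4,6-trihydroxybenzophenone; 2 benzyl bromide; 3 2,4-bis(benzyloxy)-6-hydroxybenzophenone; 4 2-bromo-2-methylpropanoic acid; 5 aryloxy acid; 6 mixed anhydride (not isolated); 7 coumaranone; 8 trimethylsilyldiazomethane; 9 4-silyl chromanone (not isolated); 10 chroman-3-one; 11 (R)-chroman-3-ol; 12 (R)-triol; 13 geranyl bromide; 14 target.

## Analysis of the target

The target 14 is a 2,2-dimethylchroman whose benzene ring is fully substituted. The ring oxygen O1 sits on C8a, a benzoyl group on C8, a chelated hydroxyl on C7, an (E)-geranyl chain on C6, a second hydroxyl on C5, and the pyran methylene C4 on C4a. There is one stereocentre, the carbinol carbon C3, which is R as read from the SMILES. It lies between the quaternary C2 and the benzylic C4, and with no second stereocentre to relay from it has to be set by a reagent or catalyst. The sensitive groups are the geranyl chain (destroyed by hydrogenation, cyclised onto a neighbouring phenol by acid), the electron-rich acylphloroglucinol nucleus (ambident towards alkylating agents, easily oxidised) and the diaryl ketone. The real difficulty is regiochemical: which of three phloroglucinol oxygens becomes O1 relative to the benzoyl group, and carbon against oxygen attack when the geranyl group goes on. The plan rests on one feature: the heterocycle O1–C2–C3–C4–C4a–C8a is exactly one methylene (C4) larger than the furanone ring of a 2,2-dimethylbenzofuran-3(2H)-one, in which the carbonyl carbon is bonded directly to the arene. Inserting C4 between that carbonyl and the aryl carbon gives the chroman-3-one with oxygen already at C3. The coumaranone in turn comes from a benzophenone that carries the benzoyl group and all three oxygens.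

## Retrosynthetic reasoning

**14 to 12 and 13.** The C6–C1′ bond is cut last. The geranyl alkenes would not survive the hydrogenolysis that frees the phenols, nor the Lewis acid of the ring expansion. In 12, C6 is the only unsubstituted ring carbon and lies between two phenolic hydroxyls, so the position is not in question. The forward step has to favour carbon over oxygen alkylation and stop after one alkylation.

**12 to 11.** The two O–benzyl bonds are cut. Benzyl ethers come off under neutral reducing conditions that leave the C3 carbinol alone. The phenols must be masked in the key step, because a diazoalkane under Lewis acid would alkylate free phenols.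

**11 to 10.** The C3–H bond is cut, so the stereocentre comes from an achiral ketone under catalyst control. The two flanks of the carbonyl differ sharply, fully substituted C2 against the methylene C4, which is the difference an oxazaborolidine-catalysed hydride transfer reads. No stereochemistry has to be carried through the earlier steps.

**10 to 7 and 8.** This is the key disconnection. The bonds C3–C4 and C4–C4a are cut and C4 is excised, leaving the coumaranone 7 and the one-carbon reagent 8. The cut is made here because the C3 oxygen then arrives as a carbonyl, with no oxidation of a chroman or chromene needed, and because the ring oxygen of 7 is simply a phenol oxygen of 1. The forward reaction must add the diazo carbon to the furanone carbonyl and then move the aryl carbon, not C2.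

**7 to 5 (through 6).** The aryl–acyl bond C3–C3a (benzofuranone numbering) is cut, to be made by intramolecular acylation. The tether allows closure only onto the CH next to the ether oxygen. The opposite order, C-acylation of the arene with an α-bromoacyl halide followed by O-closure, was rejected. It needs a strong metal-halide Lewis acid on an acyl-deactivated ring, and such acids strip aryl benzyl ethers, most readily one lying ortho to the new ketone. Once a benzyl group is lost, the choice of phenol for the furanone closure is open again. Activation as the mixed anhydride 6 needs no metal Lewis acid.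

**5 to 3 and 4.** The O1–C2 ether bond is cut. The only free phenol of 3 is the one ortho to the benzoyl group, which fixes O1 next to C8 without ambiguity.

**3 to 1 and 2.** Two O–benzyl bonds are cut. After the para and one ortho hydroxyl of 1 are benzylated, the last hydroxyl is locked in a hydrogen bond to the ketone and resists. One step therefore masks both future free phenols and singles out the future ring oxygen.

## Alternatives that were turned down

**Alternative 1:** The C8–carbonyl bond and the C7–O bond would be cut together. Fluoride would unmask a C7–C8 aryne from the silyl triflate A1. Benzoic acid A2 would add through oxygen at C7, and the C8 aryl anion would take the benzoyl group by intramolecular acyl transfer, giving the bis-MOM ether A3.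
- For: two substituents arrive in one operation. The C8a oxygen polarises the aryne so that the nucleophile should attack the distal carbon C7, which is the right sense. The geranyl chain is already in place, so there is no late C/O-alkylation problem. On that last point it is stronger than the chosen route.
- Against: A1 is itself a hexasubstituted arene with a stereocentre, so every regiochemical question is moved into a long precursor synthesis. The aryne is generated ortho to a geranyl chain placed for intramolecular ene or [2+2] capture. Acyl transfer must beat simple protonation of the aryl anion. Acidic removal of two MOM ethers next to a geranyl chain invites cyclisation onto the phenol.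
- Comparison: the chosen route takes benzoyl group and oxygen pattern ready-made from 1 and is far shorter. It pays with a late geranylation of moderate selectivity.

**Alternative 2:** The bonds C4–C3 and O1–C2 would be cut. A chiral phosphoric acid would dehydrate the ortho-hydroxybenzyl alcohol A4 to an ortho-quinone methide, which would add across the isobutenyl pinacol boronate A5 to give the 3-boryl chroman A6. Stereoretentive C–B oxidation would follow.
- For: ring, gem-dimethyl carbon and C3 stereocentre in one catalytic step. The polarity matches (O1 to the dimethyl-bearing carbon). Oxidation of the boronate is stereospecific. On convergence and on setting the stereocentre during ring construction it is stronger.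
- Against: the methide carbon is unsubstituted, so the only new stereocentre lies on the dienophile, remote from the catalyst's contact with the quinone methide oxygen. Alkenyl boronates are weak nucleophiles. The quinone methide can instead be trapped by the geranyl alkene or a phenol, or can dimerise. Brønsted acid and geranyl are a poor pair. A4 needs its own regiocontrolled synthesis.
- Comparison: several unknowns are stacked in one step. The chosen route separates ring construction from stereocontrol and uses a ketone reduction with a clear steric model.

**Alternative 3:** The bonds C4a–C4 and O1–C2 would be cut. The para-benzylated dihydroxybenzophenone A7 would condense with 3-methylbut-2-enal A8 and close by oxa-6π electrocyclisation to the chromene A9. Jacobsen epoxidation of the C3=C4 bond with a chiral (salen)MnCl catalyst and reductive opening at C4 would follow.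
- For: the two hydroxyls of A7 are equivalent, so regiochemistry is trivial. Chromene formation on acylphloroglucinols and the epoxidation of 2,2-dimethylchromenes have the strongest precedent of anything considered here. On precedent and on expected enantioselectivity it is at least as strong as the chosen route.
- Against: the free phenol of A9 must be protected before an oxidant is used. The epoxide of a 5,7-dioxygenated chromene is an extremely labile benzylic epoxide. The oxygen placed on C4 then has to be removed again by hydride at the benzylic carbon without touching the diaryl ketone, an oxidation-state detour.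
- Comparison: the chosen route puts oxygen on C3 only and passes through the stable achiral ketone 10, from which either enantiomer can be reached and unwanted alcohol recycled. The chromene chemistry is kept in reserve as the fallback for the key step.

Key step: step 4

Remark on the chemistry: whether the silyl group of 9 moves from carbon to oxygen before work-up does not matter, since acidic work-up leads to 10 either way.

## Route

Step 1
Reactants: 1 2,4,6-trihydroxybenzophenone; 2 benzyl bromide
Product: 3 2,4-bis(benzyloxy)-6-hydroxybenzophenone
Conditions: BnBr (2.1 equiv), K2CO3, DMF, rt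
Reagents that add atoms: benzyl bromide 2, BrCc1ccccc1
Why: Williamson etherification; the para hydroxyl and one of the two equivalent ortho hydroxyls react, while the remaining ortho hydroxyl is held in a hydrogen bond to the ketone and is left as the only free phenol, the future ring oxygen.

Step 2
Reactants: 3 2,4-bis(benzyloxy)-6-hydroxybenzophenone; 4 2-bromo-2-methylpropanoic acid
Product: 5 2-[2-benzoyl-3,5-bis(benzyloxy)phenoxy]-2-methylpropanoic acid
Conditions: NaOH (powdered), 2-butanone, 50 °C; then aq. HCl
Reagents that add atoms: 2-bromo-2-methylpropanoic acid 4, CC(C)(Br)C(=O)O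
Why: Bargellini-type O-alkylation, the standard preparation of α-aryloxyisobutyric acids; the α-bromo carboxylate ionises to an α-lactone-like electrophile that even a hindered, chelated phenoxide attacks at the tertiary carbon. The only free phenol of 3 is the nucleophile, so O1 is fixed next to the benzoyl group.

Step 3
Reactants: 5 2-[2-benzoyl-3,5-bis(benzyloxy)phenoxy]-2-methylpropanoic acid
Product: 7 7-benzoyl-4,6-bis(benzyloxy)-2,2-dimethylbenzofuran-3(2H)-one, via mixed carboxylic trifluoroacetic anhydride 6 (not isolated)
Conditions: (CF3CO)2O, CH2Cl2, 0 °C → rt
Reagents that add atoms: none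
Why: Intramolecular Friedel–Crafts acylation through the mixed anhydride; the only carbon in reach is the CH ortho to the ether oxygen, which is ortho, ortho and para to three oxygens and therefore reactive without a metal Lewis acid, so the benzyl ethers are kept. The gem-dimethyl group favours closure of the five-membered ring.

Step 4
Reactants: 7 7-benzoyl-4,6-bis(benzyloxy)-2,2-dimethylbenzofuran-3(2H)-one; 8 trimethylsilyldiazomethane
Product: 10 8-benzoyl-5,7-bis(benzyloxy)-2,2-dimethylchroman-3-one, via 4-(trimethylsilyl)chroman-3-one 9 (not isolated)
Conditions: Me3SiCHN2 (hexanes), BF3·OEt2, CH2Cl2, −78 → −20 °C; then 1 M HCl, THF, rt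
Reagents that add atoms: trimethylsilyldiazomethane 8, C[Si](C)(C)C=[N+]=[N-]
Why: BF3 activates the furanone carbonyl of 7 and the nucleophilic diazo carbon of 8 adds to it, giving a β-oxido diazonium species. Loss of N2 is coupled to a 1,2-shift of the aryl carbon from the carbonyl carbon to the diazo carbon, which forms C3–C4 and C4–C4a (chroman numbering) and gives the silyl ketone 9; acid then replaces silicon by hydrogen. The closest known reaction type is the Lewis-acid-promoted homologation of 1-indanones and 1-tetralones with Me3SiCHN2, a Tiffeneau–Demjanov-type shift in which the aryl group migrates to give the β-ketone. The six-membered ring arises by expansion of the five-membered one through migration, not by a cyclisation, so no closure mode has to be met. No stereocentre survives, since the silylated C4 of 9 becomes a methylene. Aryl over alkyl migration is needed: the migrating carbon is ortho, ortho and para to three oxygens and stabilises the bridged transition state, whereas C2 is fully substituted, carries the electron-withdrawing O1 and would have to move towards the bulky silyl group. Attack at the furanone carbonyl and not at the benzoyl carbonyl is needed: the diaryl ketone is flanked by two ortho substituents and twisted out of conjugation. A single insertion is needed: 9 is too hindered to accept a second diazoalkane, which is the advantage of 8 over diazomethane.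

Step 5
Reactants: 10 8-benzoyl-5,7-bis(benzyloxy)-2,2-dimethylchroman-3-one
Product: 11 (R)-8-benzoyl-5,7-bis(benzyloxy)-2,2-dimethylchroman-3-ol
Conditions: (S)-Me-CBS oxazaborolidine (15 mol%), BH3·SMe2 (0.7 equiv), THF, −20 °C; then MeOH
Reagents that add atoms: none
Why: Corey–Bakshi–Shibata reduction; the ketone binds the catalyst boron anti to its larger flank, the quaternary C2, and hydride comes from the nitrogen-bound borane, which with the (S)-catalyst should give the 3R alcohol, the same sense as for tert-alkyl and aryl methyl ketones. The di-ortho-substituted diaryl ketone should react much more slowly than the aliphatic one under substoichiometric borane.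

Step 6
Reactants: 11 (R)-8-benzoyl-5,7-bis(benzyloxy)-2,2-dimethylchroman-3-ol
Product: 12 (R)-8-benzoyl-2,2-dimethylchroman-3,5,7-triol
Conditions: H2 (1 atm), 10% Pd/C, EtOAc, rt
Reagents that add atoms: none
Why: Hydrogenolysis of two aryl benzyl ethers; the C3–O bond is not benzylic and the stereocentre is untouched. The hindered diaryl ketone is expected to be reduced more slowly, so the reaction is stopped once two equivalents of hydrogen are taken up.

Step 7
Reactants: 12 (R)-8-benzoyl-2,2-dimethylchroman-3,5,7-triol; 13 geranyl bromide
Product: 14 [(3R)-6-[(2E)-3,7-dimethylocta-2,6-dienyl]-3,5,7-trihydroxy-2,2-dimethylchroman-8-yl](phenyl)methanone (CNP0186586.1)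
Conditions: DBU (1.1 equiv), geranyl bromide (1.0 equiv), THF, 0 °C → rt
Reagents that add atoms: geranyl bromide 13, CC(C)=CCC/C(C)=C/CBr
Why: C-alkylation of an ambident acylphloroglucinol phenolate at C6, the only unsubstituted ring carbon, flanked by both phenolic oxygens; direct SN2 displacement at the primary allylic bromide keeps the E geometry. An amidinium phenolate in a weakly polar solvent favours carbon over oxygen attack, the C3 alcohol is not deprotonated, and one equivalent of 13 limits double alkylation.

## Compound list

1 | 2,4,6-trihydroxybenzophenone | O=C(c1ccccc1)c1c(O)cc(O)cc1O | starting material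
2 | benzyl bromide | BrCc1ccccc1 | starting material
3 | 2,4-bis(benzyloxy)-6-hydroxybenzophenone | O=C(c1ccccc1)c1c(O)cc(OCc2ccccc2)cc1OCc1ccccc1 | intermediate
4 | 2-bromo-2-methylpropanoic acid | CC(C)(Br)C(=O)O | starting material
5 | 2-[2-benzoyl-3,5-bis(benzyloxy)phenoxy]-2-methylpropanoic acid | CC(C)(Oc1cc(OCc2ccccc2)cc(OCc2ccccc2)c1C(=O)c1ccccc1)C(=O)O | intermediate
6 | mixed anhydride of 5 with trifluoroacetic acid | CC(C)(Oc1cc(OCc2ccccc2)cc(OCc2ccccc2)c1C(=O)c1ccccc1)C(=O)OC(=O)C(F)(F)F | intermediate (not isolated)
7 | 7-benzoyl-4,6-bis(benzyloxy)-2,2-dimethylbenzofuran-3(2H)-one | CC1(C)Oc2c(C(=O)c3ccccc3)c(OCc3ccccc3)cc(OCc3ccccc3)c2C1=O | intermediate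
8 | trimethylsilyldiazomethane | C[Si](C)(C)C=[N+]=[N-] | starting material
9 | 8-benzoyl-5,7-bis(benzyloxy)-2,2-dimethyl-4-(trimethylsilyl)chroman-3-one (racemic at C4) | CC1(C)Oc2c(C(=O)c3ccccc3)c(OCc3ccccc3)cc(OCc3ccccc3)c2C([Si](C)(C)C)C1=O | intermediate (not isolated)
10 | 8-benzoyl-5,7-bis(benzyloxy)-2,2-dimethylchroman-3-one | CC1(C)Oc2c(C(=O)c3ccccc3)c(OCc3ccccc3)cc(OCc3ccccc3)c2CC1=O | intermediate
11 | (R)-8-benzoyl-5,7-bis(benzyloxy)-2,2-dimethylchroman-3-ol | O=C(c1ccccc1)c1c(OCc2ccccc2)cc(OCc2ccccc2)c2c1OC(C)(C)[C@H](O)C2 | intermediate
12 | (R)-8-benzoyl-2,2-dimethylchroman-3,5,7-triol | O=C(c1ccccc1)c1c(O)cc(O)c2c1OC(C)(C)[C@H](O)C2 | intermediate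
13 | geranyl bromide, (E)-1-bromo-3,7-dimethylocta-2,6-diene | CC(C)=CCC/C(C)=C/CBr | starting material
14 | [(3R)-6-[(2E)-3,7-dimethylocta-2,6-dienyl]-3,5,7-trihydroxy-2,2-dimethylchroman-8-yl](phenyl)methanone | CC(C)=CCC/C(C)=C/Cc1c(O)c2c(c(C(=O)c3ccccc3)c1O)OC(C)(C)[C@H](O)C2 | target

Total step count: 7. Longest linear sequence: 7 steps (1 to 14).

## Steps least certain to work

**Step 4 (key step).** The most likely failure is that the diazoalkane does not add: the furanone carbonyl is deactivated by donation from three oxygens and shielded by the gem-dimethyl carbon and the peri benzyloxy group, so 8 may decompose unproductively. The second risk is migration of C2 instead of the aryl carbon, or closure of the adduct to an epoxide. A change of Lewis acid (Sc(OTf)3, AlMe3) would be tried first. The fallback proper leaves the coumaranone and runs from 3 to 10 by known chemistry. Compound 3 is condensed with 3-methylbut-2-enal (ethylenediammonium diacetate, xylene, reflux; condensation at the free ortho carbon and oxa-6π closure) to 8-benzoyl-5,7-bis(benzyloxy)-2,2-dimethyl-2H-chromene F1. Its C3=C4 bond is epoxidised with dimethyldioxirane (acetone, 0 °C) to racemic 8-benzoyl-5,7-bis(benzyloxy)-2,2-dimethyl-3,4-epoxychroman F2. Catalytic ZnI2 in CH2Cl2 then brings about the Meinwald rearrangement, ionisation of the benzylic C4–O bond and a 1,2-hydride shift from C3, returning to the route at 10.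

**Step 3.** The activated acid may lose carbon monoxide, because the resulting cation is stabilised by the aryloxy oxygen and two methyl groups, or the arene may be trifluoroacetylated intermolecularly. The fallback installs the methyl groups after ring closure and runs from 3 to 7. Compound 3 is O-alkylated with bromoacetic acid (NaH, DMF) to 2-[2-benzoyl-3,5-bis(benzyloxy)phenoxy]acetic acid F3, whose acylium has no such fragmentation pathway. Trifluoroacetic anhydride converts it through the mixed carboxylic trifluoroacetic anhydride F4 into 7-benzoyl-4,6-bis(benzyloxy)benzofuran-3(2H)-one F5. Exhaustive C-methylation at C2 (iodomethane, K2CO3, DMF), passing through racemic 7-benzoyl-4,6-bis(benzyloxy)-2-methylbenzofuran-3(2H)-one F6, gives 7.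

**Step 5.** Uncatalysed borane reduction could erode the enantioselectivity, and over-reduction could reach the diaryl ketone. The fallback replaces catalyst control by resolution and runs from 10 to 11. NaBH4 (MeOH, −20 °C) gives racemic 8-benzoyl-5,7-bis(benzyloxy)-2,2-dimethylchroman-3-ol F7. Lipase-catalysed acetylation (immobilised Candida antarctica lipase B, vinyl acetate, toluene) should acylate one enantiomer, by the usual size-based preference of lipases expected to be the R alcohol, giving (R)-8-benzoyl-5,7-bis(benzyloxy)-2,2-dimethylchroman-3-yl acetate F8. After separation this is methanolysed (K2CO3, MeOH) to 11. The left-over enantiomer of F7 is returned to 10 by Dess–Martin oxidation.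

**Step 6.** Hydrogenation may go on to reduce the diaryl ketone before both benzyl ethers are gone. The fallback is non-reductive and runs from 11 to 12 without a new compound: BCl3 with pentamethylbenzene as benzyl-cation scavenger in CH2Cl2 at −78 °C.

**Step 7.** Alkylation at the C5 oxygen may compete with alkylation at C6, and a second alkylation at C6 with loss of aromaticity is possible. The fallback makes the oxygen-alkylated compound on purpose and runs from 12 to 14. The non-chelated C5 hydroxyl is alkylated with 13 (K2CO3, acetone) to (R)-8-benzoyl-5-[(E)-geranyloxy]-2,2-dimethylchroman-3,7-diol F9. Montmorillonite K10 (CH2Cl2, 0 °C) then promotes the 1,3-shift of the allyl group from oxygen to the adjacent free carbon C6, giving 14. The same treatment would recover any O-alkylated material from step 7.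

## Further compounds

F1 | step 4 | 8-benzoyl-5,7-bis(benzyloxy)-2,2-dimethyl-2H-chromene | CC1(C)C=Cc2c(OCc3ccccc3)cc(OCc3ccccc3)c(C(=O)c3ccccc3)c2O1
F2 | step 4 | racemic 8-benzoyl-5,7-bis(benzyloxy)-2,2-dimethyl-3,4-epoxychroman | CC1(C)Oc2c(C(=O)c3ccccc3)c(OCc3ccccc3)cc(OCc3ccccc3)c2C2OC21
F3 | step 3 | 2-[2-benzoyl-3,5-bis(benzyloxy)phenoxy]acetic acid | OC(=O)COc1cc(OCc2ccccc2)cc(OCc2ccccc2)c1C(=O)c1ccccc1
F4 | step 3 | mixed anhydride of F3 with trifluoroacetic acid | O=C(COc1cc(OCc2ccccc2)cc(OCc2ccccc2)c1C(=O)c1ccccc1)OC(=O)C(F)(F)F
F5 | step 3 | 7-benzoyl-4,6-bis(benzyloxy)benzofuran-3(2H)-one | O=C1COc2c(C(=O)c3ccccc3)c(OCc3ccccc3)cc(OCc3ccccc3)c21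
F6 | step 3 | racemic 7-benzoyl-4,6-bis(benzyloxy)-2-methylbenzofuran-3(2H)-one | CC1Oc2c(C(=O)c3ccccc3)c(OCc3ccccc3)cc(OCc3ccccc3)c2C1=O
F7 | step 5 | racemic 8-benzoyl-5,7-bis(benzyloxy)-2,2-dimethylchroman-3-ol | O=C(c1ccccc1)c1c(OCc2ccccc2)cc(OCc2ccccc2)c2c1OC(C)(C)C(O)C2
F8 | step 5 | (R)-8-benzoyl-5,7-bis(benzyloxy)-2,2-dimethylchroman-3-yl acetate | O=C(c1ccccc1)c1c(OCc2ccccc2)cc(OCc2ccccc2)c2c1OC(C)(C)[C@H](OC(C)=O)C2
F0 | step 6 | none | none
F9 | step 7 | (R)-8-benzoyl-5-[(E)-geranyloxy]-2,2-dimethylchroman-3,7-diol | O=C(c1ccccc1)c1c(O)cc(OC/C=C(\C)CCC=C(C)C)c2c1OC(C)(C)[C@H](O)C2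
A1 | alternative 1 | (R)-6-[(E)-geranyl]-3,5-bis(methoxymethoxy)-2,2-dimethyl-8-(trimethylsilyl)chroman-7-yl trifluoromethanesulfonate | CC(C)=CCC/C(C)=C/Cc1c(OCOC)c2c(c([Si](C)(C)C)c1OS(=O)(=O)C(F)(F)F)OC(C)(C)[C@H](OCOC)C2
A2 | alternative 1 | benzoic acid | OC(=O)c1ccccc1
A3 | alternative 1 | (R)-8-benzoyl-6-geranyl-7-hydroxy-3,5-bis(methoxymethoxy)-2,2-dimethylchroman | CC(C)=CCC/C(C)=C/Cc1c(OCOC)c2c(c(C(=O)c3ccccc3)c1O)OC(C)(C)[C@H](OCOC)C2
A4 | alternative 2 | 5-[(E)-geranyl]-2,6-dihydroxy-3-(hydroxymethyl)-4-(triisopropylsilyloxy)benzophenone | CC(C)=CCC/C(C)=C/Cc1c(O[Si](C(C)C)(C(C)C)C(C)C)c(CO)c(O)c(C(=O)c2ccccc2)c1O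
A5 | alternative 2 | 4,4,5,5-tetramethyl-2-(2-methylprop-1-en-1-yl)-1,3,2-dioxaborolane | CC(C)=CB1OC(C)(C)C(C)(C)O1
A6 | alternative 2 | 8-benzoyl-6-geranyl-7-hydroxy-2,2-dimethyl-3-(pinacolboryl)-5-(triisopropylsilyloxy)chroman, C3 configured as in the target | CC(C)=CCC/C(C)=C/Cc1c(O[Si](C(C)C)(C(C)C)C(C)C)c2c(c(C(=O)c3ccccc3)c1O)OC(C)(C)[C@H](B1OC(C)(C)C(C)(C)O1)C2
A7 | alternative 3 | 4-(benzyloxy)-2,6-dihydroxybenzophenone | O=C(c1ccccc1)c1c(O)cc(OCc2ccccc2)cc1O
A8 | alternative 3 | 3-methylbut-2-enal | CC(C)=CC=O
A9 | alternative 3 | 8-benzoyl-5-(benzyloxy)-7-hydroxy-2,2-dimethyl-2H-chromene | CC1(C)C=Cc2c(OCc3ccccc3)cc(O)c(C(=O)c3ccccc3)c2O1
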